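## The problem

Target 33 has three rings joined through one carbon. A pentasubstituted tropone (ring A) is fused along a C–C edge to a dihydrofuran (ring F). The oxygen-bearing sp3 carbon of ring F is also the spiro carbon C1 of a cyclohexane (ring B: C1 spiro, C2 CH–CH3, C3, C4, C5 CH–C(CH3)2OH, C6 quaternary with CH3 and CH2CH2CO2H).

All four stereocentres are contiguous on ring B (C5 S, C6 R, C1 S, C2 R). The C2 and C6 methyl groups are cis to each other and trans to the ring F oxygen. With the C5 substituent equatorial, both methyls and the C1–O bond are axial, so C2 is not the epimer that equilibration would give and has to be set kinetically.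

Control can be relayed around the ring. C5 comes with carvone and directs the two alkylations at C6. The axial C6 methyl shields one face of C1. The C1 oxygen can then steer hydrogen to C2.

Several groups are fragile: the tertiary alcohol (elimination, O–H insertion by carbenoids), the acid-labile enol ethers that precede ring F, and the tropone (reducible, a vinylogous ester). One carboxyl must also end as a methyl ester and the other as the free acid.

The feature that opens the key step lies in ring A, whose atoms are labelled a–g here: Ca ester-bearing, Cb carbonyl, Cc C-methyl, Cd O-bearing fusion carbon, Ce CH2-bearing fusion carbon, Cf CH, Cg C-methyl. Ca–Cb–Cc is a three-carbon unit at the oxidation level of a 3-siloxy-2-diazopent-3-enoate. Cd–Ce–Cf–Cg with the ring F oxygen is a 1-alkoxy-1,3-diene. Because C1 is quaternary, ring F cannot aromatise to a furan, so this dienyl ether is a stable compound. The sp3 centres created in ring A are all removed when the tropone is formed.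

## Retrosynthesis

**33 to 31 and 30.** The carboxylic acid is taken back to a primary alcohol (31) and both alcohols to silyl ethers (30). No bond of the skeleton is cut. The point is that the chain stays inert through hydride, ylide and carbenoid chemistry and that two esters never have to be told apart. The forward oxidation must leave the tertiary alcohol and the tropone alone.

**30 to 28.** The tropone is taken back to a cycloheptadiene silyl enol ether by adding back H at Cg, Cc and Cd and silicon on the Cb oxygen. This changes an aromatic ring into one with three sp3 carbons that a cycloaddition can reach. The forward step needs two hydride abstractions by DDQ without loss of the ring F C–O bond.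

**28 to 23 and 26 (key cut).** The bonds Ca–Cg and Cc–Cd are cut. This divides the seven carbons 3 + 4 along their natural polarity: the diazo carbon is the electrophile and the diene terminus the nucleophile. The neighbouring cut, joining a finished tropone to ring B through ring F, would need a pentasubstituted halotropone; here ring A comes from a two-step diazo ester. Dienyl ether 23 holds every stereocentre but no ring A. The forward reaction must select the Z-propenyl alkene over the ring F alkene and carry the cyclopropane through a Cope shift.

**26 to 25 to 24.** The silyl enol ether and the diazo group are removed in turn, back to commercial methyl 3-oxopentanoate.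

**23 to 20 (with 21), 18, 16 and 14.** The propenyl C=C is cut by a Wittig disconnection, the formyl C–C bond by a Vilsmeier disconnection, and the enol ether is taken back to a γ-lactone. Each precursor is simpler by one functional group. The Wittig step must be Z-selective, because only a cis-disubstituted alkene accepts the carbenoid.

**14 to 13 to 12.** The C2–H bond is cut first (hydrogenation). Then the C1–O bond and the CH2–CH2 bond of the lactone are cut (oxidative lactone annulation with acetic acid as the two-carbon unit). The alternative of adding a carbon nucleophile to a C1 ketone would put carbon, not oxygen, on the face away from the axial C6 methyl and give the wrong C1 epimer. Bringing oxygen in last, onto an allyl cation, uses the same shielding in the right sense. The ring alkene kept in 13 lets the lactone oxygen direct hydrogen to C2.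

**12 to 11 to 9 to 8.** The chain oxygen is removed back to an allyl group, and the exocyclic methylene back to the ketone. Hydroboration is placed after methylenation so that no ketone competes for the borane.

**8 to 5 to 3 to 2 to 1.** The C6–allyl and C6–methyl bonds are cut as enolate alkylations; methyl first and allyl second puts the allyl group trans to the C5 substituent. The tertiary alcohol is taken back to the isopropenyl group of (S)-carvone. Hydration comes first so that this alkene is gone before steps 6, 8 and 9.

## Roads not taken

**Alternative 1:** Ring B would be made by a catalytic asymmetric Diels–Alder reaction. The cuts are C6–C1 and C5–C4. A chiral N-protonated oxazaborolidine would activate an E-configured α-methyl enal carrying the protected carbinol on its β-carbon, and a 1-siloxy-2-methyldiene would add endo to give aldehyde A1.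

- Merits: C5, C6 and the C1 oxygen are set in one catalytic step; the two C6 substituents are differentiated from the start; no enolate alkylation next to a bulky group is needed; either enantiomer is available.
- Weak points: the dienophile is α,β-disubstituted with a tertiary β-substituent, a poorly reactive class for this catalysis. Both partners need their own syntheses. A1 solves only ring B; the aldehyde must still be extended and the allylic silyl ether turned into the C1 methylene before rings F and A can be built as in the chosen plan.
- Comparison: in catalyst control and in avoiding the hindered alkylation of step 4 this road is better. The chosen plan sets against it that (S)-carvone already holds C5, all ring B carbons and the C2 methyl, and reaches 8 in four steps.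

**Alternative 2:** Ring B would be closed by an enolate Claisen ring contraction. The cut is C5–C6. The silyl ketene acetal of a δ-lactone with a tertiary allylic C–O bond would rearrange through a boat to acid A2, transferring chirality to C5 and C6.

- Merits: the quaternary carbon comes from a concerted, predictable transition state; the acid is a direct precursor of the carbinol (two methyl additions); the chain arrives already protected.
- Weak points: the lactone needs an enantioselective synthesis of a tertiary allylic carbinol and a defined trisubstituted alkene. A2 has no oxygen at C1 (it is an alkene CH), so the C1 functionality must be added by a regioselective oxidation. Again only ring B is solved.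
- Comparison: stereocontrol at C6 is more secure than approach control in an alkylation. The chosen plan is shorter to the same stage and starts from the chiral pool.

**Alternative 3:** Ring F would be closed by a palladium heteroannulation. The cuts are Ce–CH2 and C1–O. Zerovalent palladium from Pd(OAc)2 would insert into the C–I bond of a fully substituted iodohydroxytropone, the tropone carbon would add to the CH2 end of a semicyclic diene like 9, and the tropone oxygen would close on the π-allyl to give A3.

- Merits: this is the most convergent road and is shorter on paper than the chosen one. Ring A arrives complete and no late dehydrogenation is needed.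
- Weak points:
  - The pentasubstituted iodohydroxytropone is itself a multistep target, and as a vinylogous acid it is a poor oxygen nucleophile.
  - Palladium should add from the face away from the axial C6 methyl, so external attack of oxygen anti to the metal would give the C1 epimer of the target. Only inner-sphere delivery gives the right one.
  - The ring B alkene of A3 must then be hydrogenated face-selectively next to a reducible tropone and without a directing lactone.
  - A3 carries two methyl esters that must be told apart.
- Comparison: in step count and convergence this road wins. The chosen plan sets against it that C1 and C2 are fixed on a simple lactone before any tropone exists, and that ring A comes from a two-step diazo ester.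

Key step: step 16

Remark: centres that form as mixtures and are destroyed later (the lactol carbon of 15–17, the sp3 carbons of ring A in 27–29) are left undefined in the SMILES. TBS is tert-butyldimethylsilyl and TBDPS is tert-butyldiphenylsilyl.

## Route

Step 1
Reactants: 1 (S)-carvone
Product: 2 (5S)-5-(2-hydroxypropan-2-yl)-2-methylcyclohex-2-en-1-one
Conditions: 50% aq. H2SO4, 0 °C → rt
Reagents that add atoms: water (O)
Why: Markovnikov acid-catalysed hydration of the 1,1-disubstituted alkene through its tertiary cation; the enone is deactivated toward protonation and C5 is untouched.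

Step 2
Reactants: 2 (5S)-5-(2-hydroxypropan-2-yl)-2-methylcyclohex-2-en-1-one
Product: 3 TBS ether of 2
Conditions: TBSOTf, 2,6-lutidine, CH2Cl2, −78 → 0 °C
Reagents that add atoms: tert-butyldimethylsilyl trifluoromethanesulfonate (CC(C)(C)[Si](C)(C)OS(=O)(=O)C(F)(F)F)
Why: Silyl triflate silylation of a tertiary alcohol; the hindered TBS ether is chosen because it has to survive buffered hot acetic acid in step 8 and the Vilsmeier reagent in step 12.

Step 3
Reactants: 3 TBS ether of 2
Product: 5 6-methyl enone (methyl trans to the C5 side chain), via lithium dienolate 4 (not isolated)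
Conditions: LiN(iPr)2 (LDA), THF, −78 °C; MeI, −78 → 0 °C
Reagents that add atoms: iodomethane (CI)
Why: Kinetic α′-deprotonation of the enone gives the cross-conjugated dienolate, which is C-methylated; the new centre should be mainly trans and is erased by the next enolisation.

Step 4
Reactants: 5 6-methyl enone; 6 allyl bromide
Product: 8 6-allyl-6-methyl enone (allyl trans to the C5 side chain), via lithium dienolate 7 (not isolated)
Conditions: LiN(iPr)2 (LDA), THF, −78 → 0 °C; 6, DMPU, −78 °C → rt
Reagents that add atoms: none
Why: Enolate alkylation forming the quaternary carbon; allyl bromide should approach the enolate face opposite the bulky C5 substituent, so allyl ends trans and methyl cis to it, which sets C6.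

Step 5
Reactants: 8 6-allyl-6-methyl enone
Product: 9 methylidene diene (C1=CH2 in place of C1=O)
Conditions: Ph3PCH3Br, KOtBu, toluene, 90 °C
Reagents that add atoms: methyltriphenylphosphonium bromide (C[P+](c1ccccc1)(c1ccccc1)c1ccccc1.[Br-])
Why: Wittig methylenation under the hot alkoxide conditions used for hindered ketones; the ketone has no α-hydrogen on the C6 side, and γ-deprotonation is reversible and touches no stereocentre.

Step 6
Reactants: 9 methylidene diene
Product: 11 primary alcohol (3-hydroxypropyl chain), via B-alkyl-9-borabicyclononane 10 (not isolated)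
Conditions: 9-BBN, THF, 0 °C → rt; then aq. NaOH, H2O2, 0 °C
Reagents that add atoms: hydrogen peroxide (OO)
Why: Anti-Markovnikov hydroboration–oxidation; 9-BBN should select the isolated monosubstituted vinyl group over the conjugated exocyclic methylene, which is flanked by a quaternary carbon, and over the trisubstituted ring alkene.

Step 7
Reactants: 11 primary alcohol
Product: 12 TBDPS ether of 11
Conditions: TBDPSCl, imidazole, DMF, rt
Reagents that add atoms: tert-butyl(chloro)diphenylsilane (CC(C)(C)[Si](Cl)(c1ccccc1)c1ccccc1)
Why: Standard silylation of a primary alcohol; TBDPS is acid-stable enough for step 8 and inert to hydride, ylide and carbenoid reagents.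

Step 8
Reactants: 12 TBDPS ether of 11
Product: 13 unsaturated spirolactone (ring oxygen on C1 trans to the C6 methyl)
Conditions: Mn(OAc)3·2H2O (2.2 equiv), KOAc, AcOH, 90 °C
Reagents that add atoms: acetic acid (CC(=O)O)
Why: Oxidative free-radical γ-lactone annulation by trivalent manganese: the carboxymethyl radical adds to the exocyclic CH2 of the diene, the allyl radical is oxidised to the cation and the carboxyl group closes the five-membered ring at C1. Closure should come from the face opposite the pseudo-axial C6 methyl, which sets C1 and keeps the C2=C3 alkene.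

Step 9
Reactants: 13 unsaturated spirolactone
Product: 14 saturated spirolactone (C2 methyl cis to the C6 methyl)
Conditions: H2 (1 atm), [Ir(cod)(PCy3)(py)]PF6 (5 mol %), CH2Cl2, rt
Reagents that add atoms: none
Why: Oxygen-directed homogeneous hydrogenation of a trisubstituted alkene; the cationic iridium complex binds the lactone oxygen and delivers hydrogen syn to the C1–O bond, the face that is also free of the axial C6 methyl. This sets C2 with its methyl cis to the C6 methyl and avoids the allylic C–O hydrogenolysis expected on palladium.

Step 10
Reactants: 14 saturated spirolactone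
Product: 16 lactol (both anomers), via diisobutylaluminium lactolate 15 (not isolated)
Conditions: iBu2AlH, CH2Cl2, −78 °C; aq. potassium sodium tartrate
Reagents that add atoms: none
Why: Partial reduction of a γ-lactone; the aluminium hemiacetal is stable at −78 °C and gives the lactol on work-up, with both silyl ethers untouched.

Step 11
Reactants: 16 lactol
Product: 18 spiro 2,3-dihydrofuran, via lactol methanesulfonate 17 (not isolated)
Conditions: MsCl, Et3N, CH2Cl2, −40 → 40 °C
Reagents that add atoms: none
Why: Dehydration of a lactol through its anomeric sulfonate and elimination to the endocyclic enol ether, as used for furanoid glycals; the basic medium protects the acid-labile product.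

Step 12
Reactants: 18 spiro 2,3-dihydrofuran
Product: 20 4,5-dihydrofuran-3-carbaldehyde, via iminium chloride 19 (not isolated)
Conditions: POCl3, DMF, CH2Cl2, 0 °C → rt; aq. NaOAc
Reagents that add atoms: N,N-dimethylformamide (CN(C)C=O); water (O)
Why: Vilsmeier–Haack formylation of a cyclic enol ether at its nucleophilic β-carbon; hydrolysis of the vinylogous iminium salt gives the β-alkoxy enal, and the hindered silyl ethers should be spared.

Step 13
Reactants: 20 4,5-dihydrofuran-3-carbaldehyde; 21 ethyltriphenylphosphonium bromide
Product: 23 (Z)-propenyl dienyl ether, via ethylidenetriphenylphosphorane 22 (not isolated)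
Conditions: NaN(SiMe3)2, THF, 0 °C; then 20, −78 °C → rt
Reagents that add atoms: none
Why: Wittig reaction of a non-stabilised ylide under lithium-free conditions, which should favour the Z-alkene by kinetic oxaphosphetane formation.

Step 14
Reactants: 24 methyl 3-oxopentanoate
Product: 25 methyl 2-diazo-3-oxopentanoate
Conditions: 4-acetamidobenzenesulfonyl azide, Et3N, MeCN, 0 °C → rt
Reagents that add atoms: 4-acetamidobenzenesulfonyl azide (CC(=O)Nc1ccc(cc1)S(=O)(=O)N=[N+]=[N-])
Why: Regitz diazo transfer to the activated methylene of a β-keto ester.

Step 15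
Reactants: 25 methyl 2-diazo-3-oxopentanoate
Product: 26 methyl (3Z)-3-(tert-butyldimethylsilyloxy)-2-diazopent-3-enoate
Conditions: TBSOTf, Et3N, CH2Cl2, 0 °C
Reagents that add atoms: tert-butyldimethylsilyl trifluoromethanesulfonate (CC(C)(C)[Si](C)(C)OS(=O)(=O)C(F)(F)F)
Why: Enol silylation of an α-diazo ketone on its only enolisable side; the Z enol ether is expected, which places the terminal methyl trans to the diazo carbon.

Step 16
Reactants: 23 (Z)-propenyl dienyl ether; 26 methyl (3Z)-3-(tert-butyldimethylsilyloxy)-2-diazopent-3-enoate
Product: 28 furo-fused cycloheptadiene silyl enol ether, via cis-divinylcyclopropane 27 (not isolated)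
Conditions: Rh2(OAc)4 (2 mol %), CH2Cl2, 40 °C, slow addition of 26 (2 equiv); then toluene, 110 °C
Reagents that add atoms: none
Why: Rh2(OAc)4 (divalent rhodium) converts 26 with loss of nitrogen into a donor/acceptor vinylcarbenoid, which adds to the Z-propenyl C=C of 23 to give cyclopropane 27 with the siloxyvinyl group, the dihydrofuranyl group and the methyl all cis and the ester trans; on heating, 27 undergoes a [3,3] shift through a boat to 28. The closest known reaction type is the tandem cyclopropanation/Cope rearrangement ([4+3] annulation) of siloxyvinyl diazoacetates with 1-oxygenated and cis-substituted dienes. The three-membered ring closes by concerted carbenoid [2+1] addition; seven-membered ring A closes by strain-driven sigmatropic ring expansion that joins Cc to Cd after Ca–Cg has formed. The three new sp3 centres (Cg, Cc, Cd) get their relative configuration from stereospecific addition to the Z-alkene, the Z enol ether and the boat geometry; their sense relative to C1 is not controlled and need not be, because step 17 flattens all three. The step needs site selectivity between the two alkenes of the diene and against O–H insertion. Vinylogous donation from the ring F oxygen makes the propenyl terminus the most nucleophilic carbon, whereas the ring alkene carbon is fully substituted and flanked by spiro ring B. A cis-disubstituted alkene is accepted by such carbenoids where a trans one is not, the methyl on the vinyl terminus of the carbenoid blocks vinylogous attack, and both hydroxyls are silylated. The quaternary C1 keeps ring F from aromatising, so 23 persists under the conditions.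

Step 17
Reactants: 28 furo-fused cycloheptadiene silyl enol ether
Product: 30 bis-silyl tropone, via dienone 29 (not isolated)
Conditions: DDQ (2.5 equiv), 1,4-dioxane, rt → 80 °C
Reagents that add atoms: none
Why: DDQ dehydrogenation: hydride abstraction from the doubly allylic Cg–H gives a siloxy-stabilised pentadienyl cation that loses silicon to form the dienone. A second hydride abstraction at the allylic O–CH (Cd) and loss of the α-proton at Cc give the tropone, driven by its aromatic stabilisation.

Step 18
Reactants: 30 bis-silyl tropone
Product: 31 tropone diol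
Conditions: HF·pyridine, pyridine, THF, 0 °C → rt
Reagents that add atoms: none
Why: Fluoride-driven cleavage of the tertiary TBS and primary TBDPS ethers under buffered acidic conditions that the tropone, the methyl ester and the tertiary alcohol should tolerate.

Step 19
Reactants: 31 tropone diol
Product: 33 CNP0448476.4, via aldehyde 32 (not isolated)
Conditions: TEMPO (20 mol %), PhI(OAc)2 (2.5 equiv), MeCN/H2O 1:1, rt
Reagents that add atoms: water (O)
Why: Oxoammonium oxidation of the primary alcohol to the aldehyde, whose hydrate is oxidised on to the acid in aqueous acetonitrile; the tertiary alcohol cannot be oxidised and no ester-cleaving reagent is present.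

## Compound list

1 | (S)-carvone, (5S)-2-methyl-5-(prop-1-en-2-yl)cyclohex-2-en-1-one | CC1=CC[C@@H](CC1=O)C(C)=C | starting material
2 | (5S)-5-(2-hydroxypropan-2-yl)-2-methylcyclohex-2-en-1-one | CC1=CC[C@@H](CC1=O)C(C)(C)O | intermediate
3 | (5S)-5-[2-(tert-butyldimethylsilyloxy)propan-2-yl]-2-methylcyclohex-2-en-1-one | CC1=CC[C@@H](CC1=O)C(C)(C)O[Si](C)(C)C(C)(C)C | intermediate
4 | lithium dienolate of 3 (OLi on C1, C1=C6 and C2=C3) | CC1=CC[C@@H](C=C1O[Li])C(C)(C)O[Si](C)(C)C(C)(C)C | intermediate
5 | (5S,6R)-5-[2-(TBS-oxy)propan-2-yl]-2,6-dimethylcyclohex-2-en-1-one, 6-methyl trans to the C5 side chain (major epimer) | CC1=CC[C@@H]([C@@H](C)C1=O)C(C)(C)O[Si](C)(C)C(C)(C)C | intermediate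
6 | allyl bromide (3-bromoprop-1-ene) | C=CCBr | starting material
7 | lithium dienolate of 5 (OLi on C1, tetrasubstituted C1=C6) | CC1=CC[C@@H](C(C)=C1O[Li])C(C)(C)O[Si](C)(C)C(C)(C)C | intermediate
8 | (5S,6R)-6-allyl-5-[2-(TBS-oxy)propan-2-yl]-2,6-dimethylcyclohex-2-en-1-one, allyl trans and methyl cis to the C5 side chain | CC1=CC[C@@H]([C@@](C)(CC=C)C1=O)C(C)(C)O[Si](C)(C)C(C)(C)C | intermediate
9 | methylidene diene: 8 with C1=CH2 in place of C1=O | CC1=CC[C@@H]([C@@](C)(CC=C)C1=C)C(C)(C)O[Si](C)(C)C(C)(C)C | intermediate
10 | B-alkyl-9-borabicyclo[3.3.1]nonane: 9 with the allyl group as a 3-(9-borabicyclononan-9-yl)propyl chain | CC1=CC[C@@H]([C@@](C)(CCCB2C3CCCC2CCC3)C1=C)C(C)(C)O[Si](C)(C)C(C)(C)C | intermediate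
11 | primary alcohol: 9 with the allyl group as a 3-hydroxypropyl chain | CC1=CC[C@@H]([C@@](C)(CCCO)C1=C)C(C)(C)O[Si](C)(C)C(C)(C)C | intermediate
12 | TBDPS ether of 11 | CC1=CC[C@@H]([C@@](C)(CCCO[Si](c2ccccc2)(c2ccccc2)C(C)(C)C)C1=C)C(C)(C)O[Si](C)(C)C(C)(C)C | intermediate
13 | 6,10-dimethyl-9-[2-(TBS-oxy)propan-2-yl]-10-[3-(TBDPS-oxy)propyl]-1-oxaspiro[4.5]dec-6-en-2-one, ring oxygen trans to the 10-methyl and cis to the 10-propyl chain | O=C1CC[C@]2(O1)C(C)=CC[C@H](C(C)(C)O[Si](C)(C)C(C)(C)C)[C@@]2(C)CCCO[Si](c3ccccc3)(c3ccccc3)C(C)(C)C | intermediate
14 | 6,7-dihydro derivative of 13 (1-oxaspiro[4.5]decan-2-one), 6-methyl cis to the 10-methyl and trans to the ring oxygen | O=C1CC[C@]2(O1)[C@H](C)CC[C@H](C(C)(C)O[Si](C)(C)C(C)(C)C)[C@@]2(C)CCCO[Si](c3ccccc3)(c3ccccc3)C(C)(C)C | intermediate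
15 | diisobutylaluminium lactolate of 14 (O–Al on the former carbonyl carbon) | CC(C)C[Al](CC(C)C)OC1CC[C@]2(O1)[C@H](C)CC[C@H](C(C)(C)O[Si](C)(C)C(C)(C)C)[C@@]2(C)CCCO[Si](c3ccccc3)(c3ccccc3)C(C)(C)C | intermediate
16 | lactol: 14 with C2=O reduced to CH–OH, both anomers | OC1CC[C@]2(O1)[C@H](C)CC[C@H](C(C)(C)O[Si](C)(C)C(C)(C)C)[C@@]2(C)CCCO[Si](c3ccccc3)(c3ccccc3)C(C)(C)C | intermediate
17 | methanesulfonate of lactol 16 | CS(=O)(=O)OC1CC[C@]2(O1)[C@H](C)CC[C@H](C(C)(C)O[Si](C)(C)C(C)(C)C)[C@@]2(C)CCCO[Si](c3ccccc3)(c3ccccc3)C(C)(C)C | intermediate
18 | 6,10-dimethyl-9-[2-(TBS-oxy)propan-2-yl]-10-[3-(TBDPS-oxy)propyl]-1-oxaspiro[4.5]dec-2-ene, configuration as in 14 | C1=CC[C@]2(O1)[C@H](C)CC[C@H](C(C)(C)O[Si](C)(C)C(C)(C)C)[C@@]2(C)CCCO[Si](c3ccccc3)(c3ccccc3)C(C)(C)C | intermediate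
19 | iminium chloride: 18 with a CH=N(+)(CH3)2 group on C3 | C[N+](C)=CC1=CO[C@@]2(C1)[C@H](C)CC[C@H](C(C)(C)O[Si](C)(C)C(C)(C)C)[C@@]2(C)CCCO[Si](c3ccccc3)(c3ccccc3)C(C)(C)C.[Cl-] | intermediate
20 | aldehyde: 18 with a formyl group on C3 (1-oxaspiro[4.5]dec-2-ene-3-carbaldehyde) | O=CC1=CO[C@@]2(C1)[C@H](C)CC[C@H](C(C)(C)O[Si](C)(C)C(C)(C)C)[C@@]2(C)CCCO[Si](c3ccccc3)(c3ccccc3)C(C)(C)C | intermediate
21 | ethyltriphenylphosphonium bromide | CC[P+](c1ccccc1)(c1ccccc1)c1ccccc1.[Br-] | starting material
22 | ethylidenetriphenylphosphorane | CC=P(c1ccccc1)(c1ccccc1)c1ccccc1 | intermediate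
23 | dienyl ether: 18 with a (Z)-prop-1-enyl group on C3 | C/C=C\C1=CO[C@@]2(C1)[C@H](C)CC[C@H](C(C)(C)O[Si](C)(C)C(C)(C)C)[C@@]2(C)CCCO[Si](c3ccccc3)(c3ccccc3)C(C)(C)C | intermediate
24 | methyl 3-oxopentanoate | CCC(=O)CC(=O)OC | starting material
25 | methyl 2-diazo-3-oxopentanoate | CCC(=O)C(=[N+]=[N-])C(=O)OC | intermediate
26 | methyl (3Z)-3-(tert-butyldimethylsilyloxy)-2-diazopent-3-enoate | COC(=O)C(=[N+]=[N-])/C(O[Si](C)(C)C(C)(C)C)=C/C | intermediate
27 | cis-divinylcyclopropane: methyl 1-[(Z)-1-(TBS-oxy)prop-1-enyl]-2-methyl-3-(spiro dihydrofuran-3-yl)cyclopropane-1-carboxylate, the three carbon substituents cis and the ester trans, both facial isomers | COC(=O)C1(/C(O[Si](C)(C)C(C)(C)C)=C/C)C(C)C1C2=CO[C@@]3(C2)[C@H](C)CC[C@H](C(C)(C)O[Si](C)(C)C(C)(C)C)[C@@]3(C)CCCO[Si](c4ccccc4)(c4ccccc4)C(C)(C)C | intermediate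
28 | cycloadduct: ring A as cyclohepta-1,4-diene with CO2CH3 on Ca, OTBS on Cb, CH3 on Cc and Cg, ring F oxygen on Cd, Ce=Cf; ring B as in 14 | COC(=O)C1=C(O[Si](C)(C)C(C)(C)C)C(C)C2O[C@@]3(CC2=CC1C)[C@H](C)CC[C@H](C(C)(C)O[Si](C)(C)C(C)(C)C)[C@@]3(C)CCCO[Si](c4ccccc4)(c4ccccc4)C(C)(C)C | intermediate
29 | dienone: ring A with Cb=O, Ca=Cg and Ce=Cf, Cc and Cd still sp3 | COC(=O)C1=C(C)C=C2C(O[C@@]3(C2)[C@H](C)CC[C@H](C(C)(C)O[Si](C)(C)C(C)(C)C)[C@@]3(C)CCCO[Si](c4ccccc4)(c4ccccc4)C(C)(C)C)C(C)C1=O | intermediate
30 | bis-silyl tropone: 33 with the tertiary alcohol as TBS ether and CH2OTBDPS in place of CO2H | COC(=O)c1c(C)cc2c(c(C)c1=O)O[C@@]1(C2)[C@H](C)CC[C@H](C(C)(C)O[Si](C)(C)C(C)(C)C)[C@@]1(C)CCCO[Si](c1ccccc1)(c1ccccc1)C(C)(C)C | intermediate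
31 | tropone diol: 33 with CH2OH in place of CO2H | COC(=O)c1c(C)cc2c(c(C)c1=O)O[C@@]1(C2)[C@H](C)CC[C@H](C(C)(C)O)[C@@]1(C)CCCO | intermediate
32 | aldehyde: 33 with CHO in place of CO2H | COC(=O)c1c(C)cc2c(c(C)c1=O)O[C@@]1(C2)[C@H](C)CC[C@H](C(C)(C)O)[C@@]1(C)CCC=O | intermediate
33 | CNP0448476.4; ring B C1 S, C2 R, C5 S, C6 R | COC(=O)c1c(C)cc2c(c(C)c1=O)O[C@@]1(C2)[C@H](C)CC[C@H](C(C)(C)O)[C@@]1(C)CCC(=O)O | target

## Step count and risks

Total: 19 steps. Longest linear sequence: 17 steps (steps 1–13 and 16–19 from (S)-carvone); the diazo ester branch is steps 14–15.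

**Step 16 (key step).** The most likely failures are carbenoid addition to the ring F enol ether or insertion into an allylic C–H bond instead of cyclopropanation of the propenyl group, and a slow boat Cope shift of the all-cis cyclopropane 27, because the methyl on the third ring carbon lies under the forming bond. Any E-isomer of 23 would not react at the propenyl group at all.

Fallback: move the carbenoid addition to a monosubstituted alkene and bring in the Cg methyl afterwards.
- From aldehyde 20, methylenation with Ph3P=CH2 gives vinyl dienyl ether F1.
- F1 and 26 with Rh2(OAc)4 give the nor-methyl cycloadduct F2, through a cyclopropane with no cis substituent on its third carbon.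
- One equivalent of DDQ gives alkylidene β-keto ester F3.
- Conjugate addition of Me2CuLi with Me3SiCl to the doubly activated Ca=Cg bond gives β-keto ester F4.
- DDQ as in step 17 then returns the route to 30.

**Step 8.** The risks are partial loss of the silyl ethers or ionisation of the tertiary allylic lactone in hot acetic acid, capture of the allyl cation by acetate, and imperfect facial selectivity at C1.

Fallback: from 12, Rh2(OAc)4-catalysed cyclopropanation of the exocyclic methylene (the less substituted end of the diene) with tert-butyl diazoacetate gives spiro vinylcyclopropane ester F5. Brief treatment with CF3CO2H in CH2Cl2 at 0 °C opens the C1–CH bond to the same allyl cation, and the ester oxygen closes with loss of the tert-butyl group. This returns to 13.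

**Step 9.** Hydrogen may be delivered to the wrong face of C2=C3, or the hindered trisubstituted alkene may not reduce, because a lactone is only a moderate directing group.

Fallback: from 13, LiAlH4 gives unsaturated diol F6, whose free tertiary allylic hydroxyl on C1 binds the same iridium catalyst firmly. Directed hydrogenation gives saturated diol F7. Oxidative lactonisation with TEMPO and PhI(OAc)2 returns to 14.

**Step 13.** Z-selectivity may erode with the conjugated, vinylogous-ester aldehyde, and the E-isomer is dead weight in step 16.

Fallback: from 20, the Stork–Zhao olefination with Ph3P=CHI gives (Z)-vinyl iodide F8. Negishi coupling with MeZnCl and Pd(PPh3)4 (zerovalent palladium) proceeds with retention and returns to 23.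

**Step 17.** The second dehydrogenation may stall at dienone 29, or the acidic hydroquinone may promote β-elimination of the ring F oxygen from 29 and open ring F.

Fallback: from 28, Saegusa–Ito oxidation with Pd(OAc)2 (divalent palladium) in MeCN/DMSO gives 29 as an isolated compound. Bromination at Cc with PhNMe3Br3 gives α-bromo ketone F9. Dehydrobromination with DBU returns to 30.

## Further compounds

F1 | step 16 | vinyl dienyl ether: 18 with an ethenyl group on C3 | C=CC1=CO[C@@]2(C1)[C@H](C)CC[C@H](C(C)(C)O[Si](C)(C)C(C)(C)C)[C@@]2(C)CCCO[Si](c3ccccc3)(c3ccccc3)C(C)(C)C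
F2 | step 16 | nor-methyl cycloadduct: 28 with CH2 at Cg | COC(=O)C1=C(O[Si](C)(C)C(C)(C)C)C(C)C2O[C@@]3(CC2=CC1)[C@H](C)CC[C@H](C(C)(C)O[Si](C)(C)C(C)(C)C)[C@@]3(C)CCCO[Si](c4ccccc4)(c4ccccc4)C(C)(C)C
F3 | step 16 | alkylidene β-keto ester: 29 without the Cg methyl | COC(=O)C1=CC=C2C(O[C@@]3(C2)[C@H](C)CC[C@H](C(C)(C)O[Si](C)(C)C(C)(C)C)[C@@]3(C)CCCO[Si](c4ccccc4)(c4ccccc4)C(C)(C)C)C(C)C1=O
F4 | step 16 | β-keto ester: 28 with Cb=O and H on Ca in place of the silyl enol ether | COC(=O)C1C(C)C=C2C(O[C@@]3(C2)[C@H](C)CC[C@H](C(C)(C)O[Si](C)(C)C(C)(C)C)[C@@]3(C)CCCO[Si](c4ccccc4)(c4ccccc4)C(C)(C)C)C(C)C1=O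
F5 | step 8 | spiro vinylcyclopropane ester: tert-butyl cyclopropanecarboxylate spiro-fused at C1 of diene 12, C2=C3 retained | CC(C)(C)OC(=O)C1CC12C(C)=CC[C@H](C(C)(C)O[Si](C)(C)C(C)(C)C)[C@@]2(C)CCCO[Si](c3ccccc3)(c3ccccc3)C(C)(C)C
F6 | step 9 | unsaturated diol: 13 with the lactone reduced to a tertiary allylic alcohol on C1 and a 3-hydroxypropyl chain | OCCC[C@]1(O)C(C)=CC[C@H](C(C)(C)O[Si](C)(C)C(C)(C)C)[C@@]1(C)CCCO[Si](c2ccccc2)(c2ccccc2)C(C)(C)C
F7 | step 9 | saturated diol: F6 with C2–C3 hydrogenated, C2 methyl cis to the C6 methyl | OCCC[C@]1(O)[C@H](C)CC[C@H](C(C)(C)O[Si](C)(C)C(C)(C)C)[C@@]1(C)CCCO[Si](c2ccccc2)(c2ccccc2)C(C)(C)C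
F8 | step 13 | (Z)-vinyl iodide: 18 with a (Z)-2-iodoethenyl group on C3 | I/C=C\C1=CO[C@@]2(C1)[C@H](C)CC[C@H](C(C)(C)O[Si](C)(C)C(C)(C)C)[C@@]2(C)CCCO[Si](c3ccccc3)(c3ccccc3)C(C)(C)C
F9 | step 17 | α-bromo ketone: 29 with bromine on Cc | COC(=O)C1=C(C)C=C2C(O[C@@]3(C2)[C@H](C)CC[C@H](C(C)(C)O[Si](C)(C)C(C)(C)C)[C@@]3(C)CCCO[Si](c4ccccc4)(c4ccccc4)C(C)(C)C)C(C)(Br)C1=O
A1 | alternative 1 | ring B cyclohexene aldehyde (endo Diels–Alder adduct) | CC(C)(C)[Si](C)(C)O[C@H]1C(C)=CC[C@H](C(C)(C)O[Si](CC)(CC)CC)[C@@]1(C)C=O
A2 | alternative 2 | ring B cyclohexene acid with quaternary carbon | OC(=O)[C@H]1CCC(C)=C[C@]1(C)CCCO[Si](C)(C)C(C)(C)C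
A3 | alternative 3 | spiro dihydrofurotropone with ring B alkene and two methyl esters | COC(=O)C1=C(C)C=C2C(=C(C)C1=O)O[C@@]3(C2)C(C)=CC[C@H](C(C)(C)O[Si](CC)(CC)CC)[C@@]3(C)CCC(=O)OC
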